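**Retrosynthetic overview**
1. The ester at C6 is made last from the C6 alcohol and the epoxy acid; ring C (the carbocyclic bridge C4–C3–C2–C1=C10–C9) is closed before that by ring-closing metathesis at C1=C10.
2. Rings A (oxepane: O4, C4–C9) and B (γ-lactone: O8, C12, C11, C7, C8) are made together: O4–C9 and C7–C8 form in one Barbier allylation / acyl transfer / SN2′ etherification relay between a seven-membered lactone allylic bromide (C3–C7, C11–C13, O4) and an achiral enal (C8–C10, C14).
3. Enabling feature: the acyl carbon C12 of ring B can be tied to the ether oxygen O4 as a temporary seven-membered lactone (O4, C4, C5, C6, C7, C11, C12) that shares O4–C4–C5–C6–C7 with ring A. This ring locks the C7=C11 geometry and one face, masks O4, and releases O4 when O8 takes over the acyl group; C9 is β to the C14 ester and flanked by an allylic leaving group, so it accepts O4.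
4. The lactone bromide comes from geranyl acetate (C4 and C6 by Sharpless kinetic resolution and epoxide reduction, ring by metathesis); the epoxy acid comes from tiglyl alcohol by Sharpless epoxidation.
5. Order of ring formation: temporary seven-membered lactone → rings A and B (key step; temporary ring cleaved) → ring C → esterification.

Key step: step 13

Remark (locants used below): C1 ring CH=, C2, C3, C4 (C–CH3, bound to ether oxygen O4), C5, C6 (CH–O ester), C7, C8 (CH–O8 of the lactone), C9 (CH–O4), C10 (C–CO2Me), C11/C12/C13 (lactone ring carbon, carbonyl, methylidene), C14 (ester carbonyl); the side-chain acid is taken as drawn, the cis-dimethyl (2S,3R)-2,3-dimethyloxirane-2-carboxylic acid.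

**Step 1**
Reactants: 1 geranyl acetate
Product: 3 (2E)-6,6-dimethoxy-3-methylhex-2-en-1-yl acetate, via aldehyde 2 (not isolated)
Conditions: O3, CH2Cl2, pyridine, −78 °C; Me2S; then HC(OMe)3, MeOH, TsOH (cat.), rt
Reagents that add atoms: trimethyl orthoformate COC(OC)OC
Why: Ozonolysis should cleave the electron-rich 6,7-alkene faster than the 2,3-alkene, which is deactivated by the allylic acetate, and acetalization then masks the new aldehyde (future C1) without touching the E alkene.

**Step 2**
Reactants: 3 (2E)-6,6-dimethoxy-3-methylhex-2-en-1-yl acetate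
Product: 4 (2E)-6,6-dimethoxy-3-methylhex-2-en-1-ol
Conditions: K2CO3, MeOH, rt
Reagents that add atoms: none
Why: Base-catalysed transesterification (methanolysis) should free the allylic alcohol, the acetal being stable to base.

**Step 3**
Reactants: 4 (2E)-6,6-dimethoxy-3-methylhex-2-en-1-ol
Product: 5 (2E)-6,6-dimethoxy-3-methylhex-2-enal
Conditions: TEMPO (cat.), PhI(OAc)2, CH2Cl2, rt
Reagents that add atoms: none
Why: TEMPO-catalysed oxidation of an allylic alcohol should stop at the enal without E/Z isomerization or loss of the acetal.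

**Step 4**
Reactants: 5 (2E)-6,6-dimethoxy-3-methylhex-2-enal
Product: 6 racemic (4E)-8,8-dimethoxy-5-methylocta-1,4-dien-3-ol
Conditions: CH2=CHMgBr, THF, −78 °C; then aqueous work-up
Reagents that add atoms: vinylmagnesium bromide C=C[Mg]Br
Why: 1,2-Addition of a vinyl Grignard reagent to a β,β-disubstituted enal should give the racemic bis-allylic alcohol (C6 carbinol, C7 vinyl) that the next step resolves.

**Step 5**
Reactants: 6 racemic (4E)-8,8-dimethoxy-5-methylocta-1,4-dien-3-ol
Product: 7 (1S)-1-[(2S,3S)-3-(3,3-dimethoxypropyl)-3-methyloxiran-2-yl]prop-2-en-1-ol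
Conditions: Ti(OiPr)4 (cat.), L-(+)-diisopropyl tartrate, tBuOOH (0.55 equiv), 4 Å molecular sieves, CH2Cl2, −20 °C
Reagents that add atoms: tert-butyl hydroperoxide CC(C)(C)OO
Why: Sharpless kinetic resolution: with L-(+)-tartrate only the (S)-carbinol should be epoxidized at a useful rate, on the electron-rich trisubstituted alkene and anti to the carbinol oxygen (erythro product), which sets C4 and fixes C6, while the (R)-alcohol stays behind and is separated.

**Step 6**
Reactants: 7 (1S)-1-[(2S,3S)-3-(3,3-dimethoxypropyl)-3-methyloxiran-2-yl]prop-2-en-1-ol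
Product: 8 (3R,5S)-8,8-dimethoxy-5-methyloct-1-ene-3,5-diol
Conditions: NaAlH2(OCH2CH2OMe)2, THF, 0 °C
Reagents that add atoms: none
Why: Hydroxyl-directed reduction of a 2,3-epoxy alcohol should deliver hydride intramolecularly to the proximal carbon C5, so the C4–O bond keeps its configuration and the anti 1,3-diol results.

**Step 7**
Reactants: 8 (3R,5S)-8,8-dimethoxy-5-methyloct-1-ene-3,5-diol
Product: 9 (3R,5S)-3-[(tert-butyldimethylsilyl)oxy]-8,8-dimethoxy-5-methyloct-1-en-5-ol
Conditions: TBSCl, imidazole, DMF, 0 °C → rt
Reagents that add atoms: tert-butyldimethylsilyl chloride CC(C)(C)[Si](C)(C)Cl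
Why: Selective silylation should protect the secondary allylic hydroxyl only, the tertiary hydroxyl being too hindered under these conditions.

**Step 8**
Reactants: 9 (3R,5S)-3-[(tert-butyldimethylsilyl)oxy]-8,8-dimethoxy-5-methyloct-1-en-5-ol; 10 2-(bromomethyl)prop-2-enoic acid
Product: 12 (3R,5S)-3-[(tert-butyldimethylsilyl)oxy]-8,8-dimethoxy-5-methyloct-1-en-5-yl 2-(bromomethyl)prop-2-enoate, via acid chloride 11 (not isolated)
Conditions: 10, (COCl)2, DMF (cat.), CH2Cl2, 0 °C → rt, evaporation; 9, n-BuLi, THF, −78 °C, then 11, −78 → −20 °C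
Reagents that add atoms: none
Why: O-Acylation of a lithium tertiary alkoxide by an acid chloride at −78 °C should be faster than substitution at the allylic bromide or silyl migration, and it avoids amine bases that would attack the bromomethyl acrylate.

**Step 9**
Reactants: 12 (3R,5S)-3-[(tert-butyldimethylsilyl)oxy]-8,8-dimethoxy-5-methyloct-1-en-5-yl 2-(bromomethyl)prop-2-enoate
Product: 13 (5R,7S)-3-(bromomethyl)-5-[(tert-butyldimethylsilyl)oxy]-7-(3,3-dimethoxypropyl)-7-methyl-6,7-dihydro-5H-oxepin-2-one
Conditions: second-generation Hoveyda–Grubbs catalyst [RuCl2(H2IMes)(=CH-C6H4-2-OiPr)] (cat.), toluene (0.002 M), 80 °C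
Reagents that add atoms: none
Why: Ring-closing metathesis (carbene loaded at the vinyl group, closure onto the acrylate) should give the temporary seven-membered lactone, whose ring size forces C6 and C12 to be cis on the C7=C11 bond.

**Step 10**
Reactants: 14 methyl acrylate; 15 2,2-dimethoxyacetaldehyde
Product: 16 racemic methyl 3-hydroxy-4,4-dimethoxy-2-methylidenebutanoate
Conditions: DABCO (cat.), dioxane/H2O, rt
Reagents that add atoms: none
Why: Morita–Baylis–Hillman reaction of an acrylate with an electrophilic α-alkoxy aldehyde; the carbinol stereocentre is lost again in step 11.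

**Step 11**
Reactants: 16 racemic methyl 3-hydroxy-4,4-dimethoxy-2-methylidenebutanoate
Product: 18 methyl (2E)-2-(acetoxymethyl)-4,4-dimethoxybut-2-enoate, via secondary acetate 17 (not isolated)
Conditions: Ac2O, pyridine, DMAP (cat.), CH2Cl2, 0 °C; then DABCO (cat.), THF, 60 °C
Reagents that add atoms: acetic anhydride CC(=O)OC(C)=O
Why: Acetylation followed by DABCO-catalysed 1,3-transposition of the Morita–Baylis–Hillman acetate (SN2′ addition of the amine, return of acetate at the CH2 terminus) should give the thermodynamically favoured trisubstituted enoate with the acetal carbon trans to the ester (E).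

**Step 12**
Reactants: 18 methyl (2E)-2-(acetoxymethyl)-4,4-dimethoxybut-2-enoate
Product: 19 methyl (2E)-2-(acetoxymethyl)-4-oxobut-2-enoate
Conditions: CF3CO2H, H2O, CH2Cl2, 0 °C
Reagents that add atoms: water O
Why: Acid hydrolysis of the dimethyl acetal should free the enal (future C8), the allylic acetate, the methyl ester and the E geometry being stable to these conditions.

**Step 13**
Reactants: 13 seven-membered lactone allylic bromide; 19 methyl (2E)-2-(acetoxymethyl)-4-oxobut-2-enoate
Product: 22 oxepane (ring A) trans-fused to the α-methylidene γ-lactone (ring B) with 1-(methoxycarbonyl)vinyl at C9, via hydroxy lactone 20 (not isolated), via tertiary alcohol 21 (not isolated)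
Conditions: indium powder, DMF, rt; then Cs2CO3, rt (same flask)
Reagents that add atoms: none
Why: Indium inserts into the allylic C–Br bond of 13 and the allylindium adds through its γ-carbon C7 to the aldehyde of 19 in a six-membered chair transition state (Barbier allylation of the Dreiding–Schmidt type, as known for 2-(bromomethyl)alk-2-enoates), forming C7–C8 and the exocyclic C11=C13 alkene. The C8 alkoxide then attacks the ring carbonyl C12 (5-exo-trig acyl transfer), which closes the γ-lactone, opens the seven-membered lactone and frees the C4 alkoxide; this alkoxide adds to C9 of the 2-(acetoxymethyl)enoate and acetate leaves from the CH2 carbon (7-exo-trig oxa-Michael addition–elimination, the SN2′ etherification known for Morita–Baylis–Hillman acetates), closing the oxepane and forming O4–C9. C7: the aldehyde should approach the ring alkene anti to the neighbouring C6 silyloxy group; C8: the ring holds C6 trans to the CH2–In carbon (an E-crotyl-type reagent), so the chair with the aldehyde substituent equatorial gives the anti adduct and hence the trans-fused lactone; C9: allylic 1,3-strain with the CH2OAc group cis to C8 keeps H8 in the enoate plane and the tether delivers O4 from the C7 side. Selectivity needed: γ-attack and 1,2-addition (normal for these reagents), lactonization at C12 and not at the methyl ester (the E geometry of 19 places that ester trans to C8), and O4–C9 in place of O4–CH2 bond formation (direct displacement at CH2OAc would need a nine-membered ring). Addition of the alkoxide to the methylidene lactone is reversible and should not compete with the irreversible loss of acetate.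

**Step 14**
Reactants: 22 ring A/ring B acetal
Product: 23 the corresponding aldehyde (3-oxopropyl group at C4)
Conditions: pyridinium p-toluenesulfonate, acetone/H2O, 45 °C
Reagents that add atoms: water O
Why: Mild acid hydrolysis of the dimethyl acetal should spare the secondary silyl ether, the allylic ether and both acrylate units.

**Step 15**
Reactants: 23 aldehyde
Product: 24 the corresponding terminal alkene (but-3-enyl group at C4)
Conditions: Ph3PCH3Br, KN(SiMe3)2, THF, 0 °C; then 23, −78 °C
Reagents that add atoms: methyltriphenylphosphonium bromide C[P+](c1ccccc1)(c1ccccc1)c1ccccc1.[Br-]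
Why: Wittig methylenation: at −78 °C the unstabilized ylide should add to the aldehyde much faster than to the two acrylate-type acceptors.

**Step 16**
Reactants: 24 diene
Product: 25 tricyclic silyl ether (rings A, B and C complete)
Conditions: second-generation Hoveyda–Grubbs catalyst [RuCl2(H2IMes)(=CH-C6H4-2-OiPr)] (cat.), toluene (0.002 M), 80 °C
Reagents that add atoms: none
Why: Ring-closing metathesis of the terminal alkene onto the 2-substituted acrylate should close the seven-membered bridge (ring C), the two arms being cis on ring A, the ring size forcing the endocyclic cis (Z) enoate, and the methylidene lactone being a poor metathesis partner.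

**Step 17**
Reactants: 25 tricyclic silyl ether
Product: 26 tricyclic C6 alcohol
Conditions: HF·pyridine, pyridine, THF, 0 °C → rt
Reagents that add atoms: none
Why: Fluoride cleavage of the silyl ether under buffered acidic conditions should avoid base-induced migration of the lactone acyl group to the C6 oxygen.

**Step 18**
Reactants: 27 (2E)-2-methylbut-2-en-1-ol (tiglyl alcohol)
Product: 28 [(2R,3R)-2,3-dimethyloxiran-2-yl]methanol
Conditions: Ti(OiPr)4 (cat.), D-(−)-diisopropyl tartrate, tBuOOH, 4 Å molecular sieves, CH2Cl2, −20 °C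
Reagents that add atoms: tert-butyl hydroperoxide CC(C)(C)OO
Why: Sharpless asymmetric epoxidation with D-(−)-tartrate should give the (2R,3R)-epoxy alcohol, the cis relationship of the two methyl groups following from the E alkene.

**Step 19**
Reactants: 28 [(2R,3R)-2,3-dimethyloxiran-2-yl]methanol
Product: 29 (2S,3R)-2,3-dimethyloxirane-2-carboxylic acid
Conditions: TEMPO (cat.), PhI(OAc)2, MeCN/H2O, rt
Reagents that add atoms: water O
Why: TEMPO/PhI(OAc)2 oxidation in wet acetonitrile should take the primary alcohol to the acid through the aldehyde hydrate without opening the epoxide; the stereocentres are untouched (the C2 descriptor changes by priority only).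

**Step 20**
Reactants: 26 tricyclic C6 alcohol; 29 (2S,3R)-2,3-dimethyloxirane-2-carboxylic acid
Product: 30 target compound CNP0240298.1
Conditions: DCC, DMAP (cat.), CH2Cl2, 0 °C → rt
Reagents that add atoms: none
Why: Steglich esterification of the secondary C6 alcohol should proceed with retention at every stereocentre, the acid having no α-hydrogen to epimerize.

**Compound list**
1 | geranyl acetate, (2E)-3,7-dimethylocta-2,6-dien-1-yl acetate | CC(=O)OC/C=C(\C)CCC=C(C)C | starting material
2 | (2E)-3-methyl-6-oxohex-2-en-1-yl acetate | CC(=O)OC/C=C(\C)CCC=O | intermediate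
3 | (2E)-6,6-dimethoxy-3-methylhex-2-en-1-yl acetate | CC(=O)OC/C=C(\C)CCC(OC)OC | intermediate
4 | (2E)-6,6-dimethoxy-3-methylhex-2-en-1-ol | OC/C=C(\C)CCC(OC)OC | intermediate
5 | (2E)-6,6-dimethoxy-3-methylhex-2-enal | O=C/C=C(\C)CCC(OC)OC | intermediate
6 | racemic (4E)-8,8-dimethoxy-5-methylocta-1,4-dien-3-ol | C=CC(O)/C=C(\C)CCC(OC)OC | intermediate
7 | (1S)-1-[(2S,3S)-3-(3,3-dimethoxypropyl)-3-methyloxiran-2-yl]prop-2-en-1-ol | C=C[C@H](O)[C@@H]1O[C@@]1(C)CCC(OC)OC | intermediate
8 | (3R,5S)-8,8-dimethoxy-5-methyloct-1-ene-3,5-diol | C=C[C@H](O)C[C@@](C)(O)CCC(OC)OC | intermediate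
9 | (3R,5S)-3-[(tert-butyldimethylsilyl)oxy]-8,8-dimethoxy-5-methyloct-1-en-5-ol | C=C[C@H](O[Si](C)(C)C(C)(C)C)C[C@@](C)(O)CCC(OC)OC | intermediate
10 | 2-(bromomethyl)prop-2-enoic acid | C=C(CBr)C(=O)O | starting material
11 | 2-(bromomethyl)prop-2-enoyl chloride | C=C(CBr)C(=O)Cl | intermediate
12 | (3R,5S)-3-[(tert-butyldimethylsilyl)oxy]-8,8-dimethoxy-5-methyloct-1-en-5-yl 2-(bromomethyl)prop-2-enoate | C=C[C@H](O[Si](C)(C)C(C)(C)C)C[C@@](C)(OC(=O)C(=C)CBr)CCC(OC)OC | intermediate
13 | (5R,7S)-3-(bromomethyl)-5-[(tert-butyldimethylsilyl)oxy]-7-(3,3-dimethoxypropyl)-7-methyl-6,7-dihydro-5H-oxepin-2-one | BrCC1=C[C@H](O[Si](C)(C)C(C)(C)C)C[C@](C)(CCC(OC)OC)OC1=O | intermediate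
14 | methyl acrylate | C=CC(=O)OC | starting material
15 | 2,2-dimethoxyacetaldehyde | COC(OC)C=O | starting material
16 | racemic methyl 3-hydroxy-4,4-dimethoxy-2-methylidenebutanoate | C=C(C(=O)OC)C(O)C(OC)OC | intermediate
17 | racemic methyl 3-acetoxy-4,4-dimethoxy-2-methylidenebutanoate | C=C(C(=O)OC)C(OC(C)=O)C(OC)OC | intermediate
18 | methyl (2E)-2-(acetoxymethyl)-4,4-dimethoxybut-2-enoate | COC(OC)/C=C(\COC(C)=O)C(=O)OC | intermediate
19 | methyl (2E)-2-(acetoxymethyl)-4-oxobut-2-enoate | O=C/C=C(\COC(C)=O)C(=O)OC | intermediate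
20 | Barbier adduct: 3-methylidene seven-membered lactone whose C7 carries the CH(OH)–CH=C(CO2Me)CH2OAc chain trans to the C6 silyloxy group, C7/C8 anti (4S,6R,7S,8R in the locants of the remark) | C=C1C(=O)O[C@@](C)(CCC(OC)OC)C[C@@H](O[Si](C)(C)C(C)(C)C)[C@@H]1[C@H](O)/C=C(\COC(C)=O)C(=O)OC | intermediate
21 | trans-disubstituted α-methylidene γ-lactone with free C4 tertiary alcohol and intact (E)-2-(acetoxymethyl)enoate (4S,6R,7S,8R) | C=C1C(=O)O[C@H](/C=C(\COC(C)=O)C(=O)OC)[C@H]1[C@H](O[Si](C)(C)C(C)(C)C)C[C@@](C)(O)CCC(OC)OC | intermediate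
22 | oxepane (ring A) trans-fused at C7–C8 to the α-methylidene γ-lactone (ring B); C4 bears CH3 and 3,3-dimethoxypropyl, C6 OTBS, C9 1-(methoxycarbonyl)vinyl (4S,6R,7S,8S,9R) | C=C1C(=O)O[C@H]2[C@H]1[C@H](O[Si](C)(C)C(C)(C)C)C[C@](C)(CCC(OC)OC)O[C@@H]2C(=C)C(=O)OC | intermediate
23 | as 22 with a 3-oxopropyl group at C4 | C=C1C(=O)O[C@H]2[C@H]1[C@H](O[Si](C)(C)C(C)(C)C)C[C@](C)(CCC=O)O[C@@H]2C(=C)C(=O)OC | intermediate
24 | as 22 with a but-3-enyl group at C4 | C=C1C(=O)O[C@H]2[C@H]1[C@H](O[Si](C)(C)C(C)(C)C)C[C@](C)(CCC=C)O[C@@H]2C(=C)C(=O)OC | intermediate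
25 | target skeleton with OTBS at C6 in place of the ester (4S,6R,7S,8S,9R) | C=C1C(=O)O[C@H]2[C@H]1[C@H](O[Si](C)(C)C(C)(C)C)C[C@]1(C)CCC=C(C(=O)OC)[C@H]2O1 | intermediate
26 | target skeleton with free hydroxyl at C6 (4S,6R,7R,8S,9R) | C=C1C(=O)O[C@H]2[C@H]1[C@H](O)C[C@]1(C)CCC=C(C(=O)OC)[C@H]2O1 | intermediate
27 | (2E)-2-methylbut-2-en-1-ol (tiglyl alcohol) | C/C=C(\C)CO | starting material
28 | [(2R,3R)-2,3-dimethyloxiran-2-yl]methanol | OC[C@@]1(C)O[C@@H]1C | intermediate
29 | (2S,3R)-2,3-dimethyloxirane-2-carboxylic acid | OC(=O)[C@@]1(C)O[C@@H]1C | intermediate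
30 | CNP0240298.1 (4S,6R,7R,8S,9R; acyl group 2S,3R) | C=C1C(=O)O[C@H]2[C@H]1[C@H](OC(=O)[C@@]1(C)O[C@@H]1C)C[C@]1(C)CCC=C(C(=O)OC)[C@H]2O1 | target

**Total step count:** 20. **Longest linear sequence:** 15 (steps 1–9, 13–17, 20).

**Steps most likely to fail**

Step 13. The alkoxide relay may break down: the indium alkoxide may not transfer the acyl group, acetyl may migrate to the C8 oxygen, the tertiary alkoxide may be held back as its reversible adduct with the methylidene lactone, or the facial selectivity of the allylation may be low. Fallback: the three events are run as separate operations and the ether bond is made by palladium catalysis. Setting out from 13 and 19, a zinc-mediated Barbier reaction (zinc dust, THF/aqueous NH4Cl) is stopped at the hydroxy lactone 20, which is isolated. Camphorsulfonic acid in CH2Cl2 should then move the acyl group to the C8 oxygen to give 21. A Tsuji–Trost allylic etherification [Pd(PPh3)4 (zerovalent palladium), THF] should ionize the allylic acetate, and the tertiary hydroxyl should capture the 2-(methoxycarbonyl)allyl complex at C9, since capture at the CH2 terminus would need a nine-membered ring. This returns to the route at 22. No compound outside the list is made (F0).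

Step 9. Ring closure may lose against intermolecular metathesis: the carbene formed at the vinyl group must engage a hindered, electron-poor 1,1-disubstituted alkene while the ester prefers its extended conformation. Fallback (olefination in place of metathesis): setting out from 9, the tertiary alcohol is esterified with diethylphosphonoacetic acid (DCC, DMAP) to the phosphonoacetate F1. The vinyl group is cleaved by ozonolysis (O3; Me2S) to the α-silyloxy aldehyde F2, and an intramolecular Horner–Wadsworth–Emmons reaction (LiCl, iPr2NEt, MeCN, high dilution) should close the unsaturated seven-membered lactone F3. Morita–Baylis–Hillman hydroxymethylation (aqueous formaldehyde, DMAP) should give the hydroxymethyl lactone F4, and Appel bromination (CBr4, PPh3) returns to the route at 13.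

Step 16. The bridging ring may not close: both arms must be pseudo-axial on ring A, and the catalyst can be diverted into intermolecular metathesis or onto the methylidene lactone. Fallback (Horner–Wadsworth–Emmons ring closure in place of metathesis): setting out from 13, the key step is run with a phosphonate acceptor. Knoevenagel condensation of trimethyl phosphonoacetate with 15 (TiCl4, N-methylmorpholine) gives an E/Z mixture, from which the alkylidene phosphonoacetate acetal F5 (ester trans to the acetal carbon) is separated. Hydrolysis (aqueous CF3CO2H) gives the phosphonate aldehyde F6. Under the conditions of step 13, 13 and F6 should undergo the same allylation and acyl transfer followed by a plain oxa-Michael addition to give the phosphonate F7. Acetal hydrolysis (pyridinium p-toluenesulfonate, wet acetone) gives the aldehyde F8, and intramolecular Horner–Wadsworth–Emmons olefination (LiCl, DBU, MeCN) should form the C1=C10 bond and return to the route at 25.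

**Further compounds**
F0 | step 13 | none | none
F1 | step 9 | (3R,5S)-3-[(tert-butyldimethylsilyl)oxy]-8,8-dimethoxy-5-methyloct-1-en-5-yl 2-(diethoxyphosphoryl)acetate | C=C[C@H](O[Si](C)(C)C(C)(C)C)C[C@@](C)(OC(=O)CP(=O)(OCC)OCC)CCC(OC)OC
F2 | step 9 | (2R,4S)-2-[(tert-butyldimethylsilyl)oxy]-7,7-dimethoxy-4-methyl-1-oxoheptan-4-yl 2-(diethoxyphosphoryl)acetate | O=C[C@H](O[Si](C)(C)C(C)(C)C)C[C@@](C)(OC(=O)CP(=O)(OCC)OCC)CCC(OC)OC
F3 | step 9 | (5R,7S)-5-[(tert-butyldimethylsilyl)oxy]-7-(3,3-dimethoxypropyl)-7-methyl-6,7-dihydro-5H-oxepin-2-one | O=C1C=C[C@H](O[Si](C)(C)C(C)(C)C)C[C@](C)(CCC(OC)OC)O1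
F4 | step 9 | (5R,7S)-5-[(tert-butyldimethylsilyl)oxy]-7-(3,3-dimethoxypropyl)-3-(hydroxymethyl)-7-methyl-6,7-dihydro-5H-oxepin-2-one | OCC1=C[C@H](O[Si](C)(C)C(C)(C)C)C[C@](C)(CCC(OC)OC)OC1=O
F5 | step 16 | methyl (2Z)-2-(dimethoxyphosphoryl)-4,4-dimethoxybut-2-enoate | COC(OC)/C=C(\P(=O)(OC)OC)C(=O)OC
F6 | step 16 | methyl (2Z)-2-(dimethoxyphosphoryl)-4-oxobut-2-enoate | O=C/C=C(\P(=O)(OC)OC)C(=O)OC
F7 | step 16 | analogue of 22 in which C9 carries CH(CO2Me)P(O)(OMe)2 (mixture at that carbon) | C=C1C(=O)O[C@H]2[C@H]1[C@H](O[Si](C)(C)C(C)(C)C)C[C@](C)(CCC(OC)OC)O[C@@H]2C(C(=O)OC)P(=O)(OC)OC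
F8 | step 16 | analogue of 23 in which C9 carries CH(CO2Me)P(O)(OMe)2 | C=C1C(=O)O[C@H]2[C@H]1[C@H](O[Si](C)(C)C(C)(C)C)C[C@](C)(CCC=O)O[C@@H]2C(C(=O)OC)P(=O)(OC)OC
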